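The C6–C6'' biaryl bond is read as the central C–C bond of diethyl 2,3-diacetylsuccinate. In each ring A, C6 lies between the oxygen-bearing carbons C5 and C7, exactly as the α-carbon of a β-keto ester lies between its two carbonyls. One operation then joins the succinate tetraanion to two enantiopure 6-methoxy-2,3-dihydropyran-4-ones, which bring ring C, O1 and the 2S centre ready-made; C8–C8a and C4a–C5 form on each side and both rings A aromatise. The precursors are the commercial succinate and an (S)-pyranone made in two steps by asymmetric hetero-Diels–Alder chemistry; hydrogenolysis of two benzyl ethers ends the synthesis.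

Key step: step 3

Assumption: the target string fixes no configuration for the hindered C6–C6'' axis, so the axis is left uncontrolled and whichever atropisomer composition results is taken as the target.

Step 1
Reactants: 1 4,4-dimethoxybut-3-en-2-one
Product: 3 1,1-dimethoxy-3-(trimethylsilyloxy)buta-1,3-diene, via lithium dienolate 2 (not isolated)
Conditions: LiN(iPr)2 (1.05 equiv), THF, −78 °C; Me3SiCl (1.2 equiv), −78 °C → rt; non-aqueous work-up (pentane, filtration under argon), distillation
Reagents that add atoms: chlorotrimethylsilane (Me3SiCl), C[Si](C)(C)Cl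
Why: Kinetic deprotonation of the only enolisable position of 1 (the acetyl methyl group) followed by O-silylation of the cross-conjugated dienolate is standard silyl enol ether formation, as used for other 1-alkoxy-3-silyloxy dienes, and creates no stereocentre.

Step 2
Reactants: 3 1,1-dimethoxy-3-(trimethylsilyloxy)buta-1,3-diene; 4 4-(benzyloxy)benzaldehyde
Product: 6 (S)-2-[4-(benzyloxy)phenyl]-6-methoxy-2,3-dihydro-4H-pyran-4-one, via silylated aldol adduct 5 (not isolated)
Conditions: Ti(OiPr)4 (10 mol%), (S)-BINOL (20 mol%), 4 Å MS, Et2O, −20 °C; then CF3CO2H (0.2 equiv), CH2Cl2, 0 °C; NaHCO3 work-up; Et3N-deactivated silica, recrystallisation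
Reagents that add atoms: none
Why: This is a catalytic asymmetric hetero-Diels–Alder reaction in its stepwise Mukaiyama aldol–cyclisation form, known for 1-alkoxy-3-silyloxy dienes and aromatic aldehydes: the CH2 terminus of 3 should add to the Si face of the aldehyde bound to the Ti(OiPr)4–(S)-BINOL catalyst (the sense expected by analogy with other carbonyl additions under this catalyst, to be confirmed on the product and reversed with (R)-BINOL if needed), which sets the future C2 as S, and CF3CO2H then closes ring C by attack of the silyl ether oxygen on the ketene-acetal carbon with loss of methanol.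

Step 3
Reactants: 7 diethyl 2,3-diacetylsuccinate; 6 (S)-2-[4-(benzyloxy)phenyl]-6-methoxy-2,3-dihydro-4H-pyran-4-one (2.1 equiv)
Product: 10 (2S,2''S)-4',4'''-di-O-benzylsuccedaneaflavanone, via tetralithium tetraanion 8 (not isolated), via bis-adduct 9 (not isolated)
Conditions: 7 added to titrated LiN(iPr)2 (4.0 equiv), THF, −78 → 0 °C; recooled to −78 °C, 6 (2.1 equiv) in THF added; −78 → 0 °C; AcOH (6 equiv), 0 °C
Reagents that add atoms: none
Why: Proposed new method: LiN(iPr)2 removes both α-hydrogens and one hydrogen of each acetyl methyl group of 7 to give the bis(1,3-dianion) 8, whose terminal carbanions (the future C8 and C8'') attack the methoxy-bearing, ester-like carbon of two molecules of 6 (the future C8a and C8a''); the enolates formed expel methoxide to give 9, proton transfer then generates the extended enolate O–C4=C4a–C8a=C8 on each side, C4a attacks the adjacent ester carbonyl (the future C5) in a Claisen condensation, and loss of ethoxide followed by enolisation aromatises ring A. The closest known reaction types are the γ-acylation of β-keto ester dianions by esters, the Staunton–Weinreb annulation (carbanion addition to a β-methoxy enoate, Claisen-type closure onto an ester and loss of methanol to give an arene) and the biomimetic Claisen cyclisation of 3,5,7-triketo esters to acylphloroglucinols. Each of the two rings A closes in a 6-(enolexo)-exo-trig mode, C4a attacking the ester carbonyl, and aromatisation makes the closure irreversible. No stereocentre is created: C2 and C2'' are carried unchanged from 6, and the C6–C6'' axis, which arises from the central succinate bond, is not controlled. The selectivities needed are γ- over α-attack, secured because each α-carbon is fully substituted and sits in the stabilised β-keto ester enolate, and addition at C8a in preference to addition at C4 or deprotonation at C3, secured by the doubly donor-deactivated C4 carbonyl, by the reversibility of aldol-type addition at C4 against the irreversible loss of methoxide, and by using no base beyond four equivalents at −78 °C. Claisen closure is preferred to the aldol alternative (α-carbon onto C4) because the latter would build a quaternary carbon that cannot aromatise and can revert, and if O1 rather than methoxide should leave from C8a the tethered alkoxide can re-add and expel methoxide, so that both paths lead to 9.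

Step 4
Reactants: 10 (2S,2''S)-4',4'''-di-O-benzylsuccedaneaflavanone
Product: 11 succedaneaflavanone
Conditions: H2 (1 atm), 10% Pd/C, EtOAc–MeOH, rt; stopped after uptake of 2 equiv H2
Reagents that add atoms: none
Why: Heterogeneous hydrogenolysis of aryl benzyl ethers over Pd/C is fast and neutral, so both ring B phenols should be released without acid or base that could open ring C and erode C2, while the slower benzylic C2–O1 cleavage is avoided by stopping at two equivalents of hydrogen.

Compound list
1 | 4,4-dimethoxybut-3-en-2-one | CC(=O)C=C(OC)OC | starting material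
2 | lithium 4,4-dimethoxybuta-1,3-dien-2-olate (not isolated) | [Li+].C=C([O-])C=C(OC)OC | intermediate
3 | 1,1-dimethoxy-3-(trimethylsilyloxy)buta-1,3-diene | C=C(O[Si](C)(C)C)C=C(OC)OC | intermediate
4 | 4-(benzyloxy)benzaldehyde | O=Cc1ccc(OCc2ccccc2)cc1 | starting material
5 | (S)-5-[4-(benzyloxy)phenyl]-1,1-dimethoxy-5-(trimethylsilyloxy)pent-1-en-3-one (not isolated) | COC(OC)=CC(=O)C[C@H](O[Si](C)(C)C)c1ccc(OCc2ccccc2)cc1 | intermediate
6 | (S)-2-[4-(benzyloxy)phenyl]-6-methoxy-2,3-dihydro-4H-pyran-4-one | COC1=CC(=O)C[C@@H](c2ccc(OCc3ccccc3)cc2)O1 | intermediate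
7 | diethyl 2,3-diacetylsuccinate (mixture of diastereomers and enol forms) | CCOC(=O)C(C(C)=O)C(C(C)=O)C(=O)OCC | starting material
8 | tetralithium salt of the bis(1,3-dianion) of 7 (not isolated) | [Li+].[Li+].[Li+].[Li+].C=C([O-])C(=C([O-])OCC)C(C(=C)[O-])=C([O-])OCC | intermediate
9 | diethyl 2,3-bis{2-[(2S)-2-(4-benzyloxyphenyl)-4-oxo-3,4-dihydro-2H-pyran-6-yl]acetyl}succinate (not isolated; present as its Li enolates, succinate centres undefined) | CCOC(=O)C(C(=O)CC1=CC(=O)C[C@@H](c2ccc(OCc3ccccc3)cc2)O1)C(C(=O)CC1=CC(=O)C[C@@H](c2ccc(OCc3ccccc3)cc2)O1)C(=O)OCC | intermediate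
10 | (2S,2''S)-2,2''-bis[4-(benzyloxy)phenyl]-5,5'',7,7''-tetrahydroxy-[6,6''-bichroman]-4,4''-dione (4',4'''-di-O-benzylsuccedaneaflavanone) | O=C1C[C@@H](c2ccc(OCc3ccccc3)cc2)Oc2cc(O)c(-c3c(O)cc4c(c3O)C(=O)C[C@@H](c3ccc(OCc5ccccc5)cc3)O4)c(O)c21 | intermediate
11 | succedaneaflavanone, (2S,2''S)-5,5'',7,7''-tetrahydroxy-2,2''-bis(4-hydroxyphenyl)-[6,6''-bichroman]-4,4''-dione | O=C1C[C@@H](c2ccc(O)cc2)Oc2cc(O)c(-c3c(O)cc4c(c3O)C(=O)C[C@@H](c3ccc(O)cc3)O4)c(O)c21 | target

Total step count: 4
Longest linear sequence: 4 steps (1 → 3 → 6 → 10 → 11); 7 is purchased.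

Steps most likely to fail

1. Step 3 (proposed new method). What may go wrong:
- The terminal carbanions of 8 may act as bases toward C3–H of 6 instead of adding at C8a; the enolate so formed can expel O1, which opens ring C and erodes the 2S centre.
- The first annulated arm may pass a proton to the second carbanion, so that only one side reacts.
- The Claisen closure may stall at the open-chain stage 9, or be followed by base-induced opening of ring C.

Fallback, by established reactions only, setting out from aldehyde 4 and rejoining the route at 11: the annulation is abandoned and the biaryl bond is made last, by coupling two complete, regiochemically defined monomers. Claisen–Schmidt condensation of 4 with commercial 4',6'-bis(benzyloxy)-2'-hydroxyacetophenone (KOH, EtOH) should give the 2'-hydroxychalcone F1, which NaOAc in refluxing EtOH closes to racemic 5,7,4'-tri-O-benzylnaringenin F2. BCl3 (1 equiv, CH2Cl2, −78 °C) removes only the chelated 5-O-benzyl group to give racemic 7,4'-di-O-benzylnaringenin F3. Benzyltrimethylammonium dichloroiodate (CaCO3, CH2Cl2–MeOH) iodinates ortho to the free 5-OH, at C6, to give the racemic 6-iodide F4. Re-benzylation (BnBr, K2CO3, DMF), harmless to a racemate, gives racemic 5,7,4'-tri-O-benzyl-6-iodonaringenin F5, and chromatography on a chiral stationary phase provides its (S)-enantiomer F6. Ullmann homocoupling (Cu powder, DMF, 120 °C, no base) joins C6 to C6'' and gives (2S,2''S)-hexa-O-benzylsuccedaneaflavanone F7; hydrogenolysis under the conditions of step 4 gives 11.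

2. Step 2. What may go wrong: insufficient facial discrimination of the electron-rich, weakly electrophilic aldehyde on the Ti(OiPr)4–BINOL catalyst, or hydrolysis of the ketene acetal before ring closure, so that a keto lactone forms in place of the methoxypyranone.

Fallback, setting out from ketone 1 and aldehyde 4 and rejoining at 6: the silyl diene and the catalyst are replaced by a reagent-controlled boron aldol reaction. Enolisation of 1 with Ipc2BCl (the antipode that directs attack to the Si face of the aldehyde, to be assigned on a test run) and iPr2NEt in Et2O at −78 °C, then addition of 4 and non-oxidative work-up with diethanolamine, should give the (S)-aldol F8. Catalytic pyridinium p-toluenesulfonate in CH2Cl2 then closes ring C with loss of methanol to give 6, whose enantiomeric purity can be raised by recrystallisation.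

3. Step 4. What may go wrong: over-reduction on Pd/C (hydrogenolysis of the benzylic C2–O1 bonds of ring C or reduction at C4), or incomplete reaction because partly deprotected material precipitates.

Fallback, setting out from 10 and rejoining at 11: the reductive cleavage is replaced by a non-reductive benzyl transfer. BCl3 with pentamethylbenzene as cation scavenger in CH2Cl2 at −78 °C should cleave both aryl benzyl ethers by Lewis-acid activation and capture of the benzyl cation, with no hydrogen or metal surface present. No new intermediate is formed.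

Further compounds
F1 | step 3 | (E)-1-[2,4-bis(benzyloxy)-6-hydroxyphenyl]-3-[4-(benzyloxy)phenyl]prop-2-en-1-one | O=C(/C=C/c1ccc(OCc2ccccc2)cc1)c1c(O)cc(OCc2ccccc2)cc1OCc1ccccc1
F2 | step 3 | racemic 5,7-bis(benzyloxy)-2-[4-(benzyloxy)phenyl]chroman-4-one | O=C1CC(c2ccc(OCc3ccccc3)cc2)Oc2cc(OCc3ccccc3)cc(OCc3ccccc3)c21
F3 | step 3 | racemic 7-(benzyloxy)-2-[4-(benzyloxy)phenyl]-5-hydroxychroman-4-one | O=C1CC(c2ccc(OCc3ccccc3)cc2)Oc2cc(OCc3ccccc3)cc(O)c21
F4 | step 3 | racemic 7-(benzyloxy)-2-[4-(benzyloxy)phenyl]-5-hydroxy-6-iodochroman-4-one | O=C1CC(c2ccc(OCc3ccccc3)cc2)Oc2cc(OCc3ccccc3)c(I)c(O)c21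
F5 | step 3 | racemic 5,7-bis(benzyloxy)-2-[4-(benzyloxy)phenyl]-6-iodochroman-4-one | O=C1CC(c2ccc(OCc3ccccc3)cc2)Oc2cc(OCc3ccccc3)c(I)c(OCc3ccccc3)c21
F6 | step 3 | (S)-5,7-bis(benzyloxy)-2-[4-(benzyloxy)phenyl]-6-iodochroman-4-one | O=C1C[C@@H](c2ccc(OCc3ccccc3)cc2)Oc2cc(OCc3ccccc3)c(I)c(OCc3ccccc3)c21
F7 | step 3 | (2S,2''S)-5,5'',7,7''-tetrakis(benzyloxy)-2,2''-bis[4-(benzyloxy)phenyl]-[6,6''-bichroman]-4,4''-dione | O=C1C[C@@H](c2ccc(OCc3ccccc3)cc2)Oc2cc(OCc3ccccc3)c(-c3c(OCc5ccccc5)cc4c(c3OCc3ccccc3)C(=O)C[C@@H](c3ccc(OCc5ccccc5)cc3)O4)c(OCc3ccccc3)c21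
F8 | step 2 | (S)-5-[4-(benzyloxy)phenyl]-5-hydroxy-1,1-dimethoxypent-1-en-3-one | COC(OC)=CC(=O)C[C@H](O)c1ccc(OCc2ccccc2)cc1
F0 | step 4 | none | none
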